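- A minute of Friday's run is not a minute of Wednesday's flask, and the repeat has to be timed with that in mind.

all flasks: catalyst 0.1 mol%; temperature 20 °C
- Wednesday's: substrate 0.20 M; the very flask that is asked about, followed so far
- Friday's: substrate 0.30 M; run made earlier
- flask: substrate 0.20 M; time 10 min

| run | time / min | target / % |
|---|---|---|
| Wednesday's | 0.500 | 25.3 |
| Wednesday's | 1.50 | 37.6 |
| Wednesday's | 3.00 | 34.5 |
| Wednesday's | 4.00 | 28.0 |
| Wednesday's | 6.00 | 23.2 |
| Friday's | 1.33 | 40.6 |
| Friday's | 3.00 | 28.4 |
| Friday's | 4.00 | 23.8 |
| Friday's | 6.00 | 19.6 |
| Friday's | 8.00 | 17.7 |

(readings scatter by 0.5 percentage points)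

- what is taken out of target is counted as made
- the numbers in the tables scatter with a standard deviation of 0.5 percentage points
- additions bring no volume worth counting

- north-east: at 10 min add catalyst, 100 % of the amount charged, then wait 3.0 min
- north-west: at 10 min raise the temperature by 20 K, then wait 3.0 min
- south-east: at 10 min take out 90 % of the target then present, then wait 3.0 min
- east: change nothing and wait 3.0 min more

- target, in percent of the substrate first charged, at 10 min
- the remedy with the largest gain of target, or "none" below 2 percentage points (north-east / north-west / south-east / east / none)
- target present, with what was taken out counted in, in percent of the substrate first charged, after north-east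
- target present, with what was taken out counted in, in percent of the substrate first charged, after north-west

- The puzzle: at 3.00 min Wednesday's flask read 34.5 % and Friday's run, at 3.00 min, read 28.4 % of its charge, 6.1 percentage points apart, with equal loading and temperature.
- A loading is a ratio, so Friday's run, charged with more substrate, also held 1.50 times the catalyst per volume, and its target fell sooner on the plain clock.
- Wednesday's 10 min comes to 6.67 min on the catalyst clock, meaning a flask's minutes times its substrate charge over Friday's charge, at equal loading and temperature.
- As a test, Friday's 4.00 min matches Wednesday's 6.00 min, and those readings, 23.8 % and 23.2 %, lie 0.6 points apart, with a scatter of 0.5 points each.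
- The reckoning here replaces Friday's tail by a chord between 6.00 min and 8.00 min, which gives 19.0 % at 6.67 min. The change of slope puts the curve 0.26 points below that chord, so the reckoning commits to 18.7 %.
- Waiting moves Wednesday's flask to 8.67 min on the clock, and north-east, whose 3.0 min run at twice the catalyst per volume, moves it to 10.7 min. Both lie later than Friday's last reading at 8.00 min, and Friday's readings were still falling up to there, so the reckoning expects both to lose target. Both runs stood at 20 °C, so the clock reads nothing about north-west.
- The forecast gave 18.7 % now, 16.6 % after north-east and 17 % after north-west, and it chose south-east. On heating it wrote: “Heating speeds relaxation to equilibrium, but the shift is unknown”.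
- The flask gave 16.9 % now, 1.8 points under the reckoning, 15.1 % after north-east and 31.6 % after north-west, and the best remedy was north-west. Gains were 15 points for north-west, 5.4 points for south-east, −1.8 points for north-east and −1.3 points for waiting.

    substrate ⇌ other conformer (K = 0.480, k = 0.0350 s⁻¹, Ea = 87.0 kJ mol⁻¹, ΔH = −41.0 kJ mol⁻¹)
    substrate + catalyst → catalyst + target (k = 75.0 M⁻¹ s⁻¹, Ea = 37.0 kJ mol⁻¹)
    catalyst + other conformer → catalyst + isomer of the product A (k = 220 M⁻¹ s⁻¹, Ea = 42.0 kJ mol⁻¹)
    target + catalyst ⇌ isomer of the product B + catalyst, rate k4*[catalyst]*[target] forward; the back reaction follows from the equilibrium constant (K = 2.60, k = 19.0 M⁻¹ s⁻¹, Ea = 53.0 kJ mol⁻¹, ΔH = −51.0 kJ mol⁻¹)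
    (constants at 20 °C)

- In Wednesday's flask target formed while substrate lasted, half of that step's turnover being done by 0.474 min. Substrate stood at 0.0814 % after 5.00 min, and target went on exchanging with isomer of the product B over the catalyst, that step alone having a relaxation half-life of 2.20 min at 10.0 min and a step enthalpy of −51.0 kJ mol⁻¹, while the forecast for north-west lay 15 points under the flask. On the catalyst clock, Wednesday's flask held 16.9 % at 6.67 min, and the neighbour charged with 0.080 M, after its 10 min, stood at 2.67 min, the clock time of Wednesday's reading of 28.0 % at 4.00 min, and held 25.1 %, 2.9 points below that reading.

The earlier runs and the new flask were computed from invented constants; noise was put on by code.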